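**Plan**

- Retrosynthesis, chain numbered C1 (benzylic) to C8 (methyl): the acetyl groups are removed, the aryl–C1 bond is cut (aryllithium plus a C1 aldehyde, the benzylic oxygen being hydrogenolysed later), and the C6–C7 bond is cut as a C6=C7 Wittig alkene. This leaves a C1–C6 unit with an acyl carbon at C1 and CH2OH at C6.
- Joining that acyl carbon to the C6 oxygen gives a seven-membered lactone; taking out the ring oxygen (retro-Baeyer–Villiger) restores the C1–C6 bond of a six-membered ketone.
- Enabling feature: C2, C4 and C6 are methylenes and C3 and C5 carry syn oxygens, so C1–C6 is a pseudo-meso array that maps onto the six ring carbons of cis-3,5-dioxygenated cyclohexanone (C1 = carbonyl carbon). The mirror plane through C1 and C4 makes its two α-methylenes enantiotopic.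
- Forward: all-cis triol, bis-silyl ether, meso ketone; oxygen insertion then gives the oxepan-2-one, the only ring formed. It is opened to an N-methoxy-N-methylamide, C7–C8 are added at C6 by Wittig reaction, the aryl group is added at C1, and hydrogenation, desilylation, acetylation and phenol release finish the target.
- Stereochemistry: the syn C3/C5 relation comes from the all-cis triol. The absolute configuration of both centres is fixed in one event, the catalyst's choice between the two enantiotopic methylenes, and no later step breaks a bond at C3 or C5.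

Key step: step 3

Assumption: the sense of induction of the chiral scandium catalyst on this meso ketone cannot be predicted with certainty. The ligand is the C2-symmetric 1,1'-(propane-1,3-diyl)bis{2-[(2,6-diisopropylphenyl)carbamoyl]piperidine 1-oxide}, available in both antipodes from L- or D-pipecolic acid, and the antipode that delivers the (4S,6R)-lactone is taken as identified in a pilot run.

Remark: the commercial triol is a dihydrate and is dried azeotropically before silylation.

**Route**

Step 1
Reactants: 1 cis,cis-cyclohexane-1,3,5-triol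
Product: 2 all-cis-3,5-bis(tert-butyldimethylsilyloxy)cyclohexan-1-ol
Conditions: TBSCl (2.1 equiv), imidazole, DMF, 0 °C to rt
Reagents that add atoms: tert-butyldimethylsilyl chloride, CC(C)(C)[Si](C)(C)Cl
Why: The three hydroxyls of the all-cis triol are homotopic, so statistical silyl ether formation can give only one bis-silyl ether, the meso alcohol, which is separated from mono- and tris-silylated material that can be recycled.

Step 2
Reactants: 2 all-cis-3,5-bis(tert-butyldimethylsilyloxy)cyclohexan-1-ol
Product: 3 cis-3,5-bis(tert-butyldimethylsilyloxy)cyclohexan-1-one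
Conditions: Dess–Martin periodinane, NaHCO3, CH2Cl2, 0 °C to rt
Reagents that add atoms: none
Why: Dess–Martin oxidation of the remaining secondary alcohol under bicarbonate buffering should give the meso ketone without base-induced β-elimination of a silyloxy group and without touching the two carbinol carbons.

Step 3
Reactants: 3 cis-3,5-bis(tert-butyldimethylsilyloxy)cyclohexan-1-one
Product: 5 (4S,6R)-4,6-bis(tert-butyldimethylsilyloxy)oxepan-2-one, via Criegee adduct 4 (not isolated)
Conditions: Sc(OTf)3 (5 mol %), chiral N,N'-dioxide ligand (6 mol %), m-CPBA (1.3 equiv), EtOAc, −20 °C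
Reagents that add atoms: m-chloroperoxybenzoic acid, OOC(=O)c1cccc(Cl)c1
Why: Baeyer–Villiger oxidation: the peracid adds to the carbonyl held by the chiral scandium complex to give Criegee adduct 4, and the α-methylene whose C–C bond lies antiperiplanar to the O–O bond migrates to oxygen with loss of 3-chlorobenzoate. The closest known reaction type is the catalytic enantioselective Baeyer–Villiger desymmetrisation of prochiral and meso cyclohexanones by chiral N,N'-dioxide–Sc(OTf)3 complexes with m-CPBA, which flavin monooxygenases also perform. The oxepan-2-one does not arise by a cyclisation but by ring expansion, a 1,2-shift of C6 from C1 to oxygen that inserts the oxygen into the C1–C6 bond of the six-membered ring. No new stereogenic carbon is created, but the mirror plane of 3 is lost, so ring carbons C3 and C5 of 3 become C4 (S) and C6 (R) of 5; their cis relation comes from the all-cis triol and their absolute sense from the ligand sphere, which should let only one of the two enantiotopic methylenes reach the migrating alignment. The step needs enantiotopic-group selectivity only, because both α-carbons are constitutionally equivalent methylenes and no regiochemical question exists; the low temperature and the aprotic solvent should keep the silyl ethers and the β-silyloxy carbonyl unit intact.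

Step 4
Reactants: 5 (4S,6R)-4,6-bis(tert-butyldimethylsilyloxy)oxepan-2-one
Product: 6 (3S,5R)-3,5-bis(tert-butyldimethylsilyloxy)-6-hydroxy-N-methoxy-N-methylhexanamide
Conditions: MeNH(OMe)·HCl, AlMe3, CH2Cl2, 0 °C to rt; aq. potassium sodium tartrate work-up
Reagents that add atoms: N,O-dimethylhydroxylamine hydrochloride, CNOC.Cl
Why: Aminolysis of the lactone by the aluminium amide made from AlMe3 and the amine salt (Weinreb amidation) is a standard lactone opening that differentiates the chain ends as amide (C1) and CH2OH (C6), and the weakly basic aluminium alkoxide of the released alcohol should not trigger silyl migration.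

Step 5
Reactants: 6 (3S,5R)-3,5-bis(tert-butyldimethylsilyloxy)-6-hydroxy-N-methoxy-N-methylhexanamide
Product: 7 (3S,5R)-3,5-bis(tert-butyldimethylsilyloxy)-N-methoxy-N-methyl-6-oxohexanamide
Conditions: Dess–Martin periodinane, NaHCO3, CH2Cl2, 0 °C; used crude at once
Reagents that add atoms: none
Why: Dess–Martin oxidation converts the primary alcohol into the α-silyloxy aldehyde under buffered, non-epimerising conditions to which the N-methoxy-N-methylamide and the silyl ethers are inert.

Step 6
Reactants: 7 (3S,5R)-3,5-bis(tert-butyldimethylsilyloxy)-N-methoxy-N-methyl-6-oxohexanamide, 8 ethyltriphenylphosphonium bromide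
Product: 10 (3S,5R,6Z)-3,5-bis(tert-butyldimethylsilyloxy)-N-methoxy-N-methyloct-6-enamide, via ethylidenetriphenylphosphorane 9 (not isolated)
Conditions: 8, KN(SiMe3)2 (slightly less than 8), THF, 0 °C; then 7, −78 °C to 0 °C
Reagents that add atoms: none
Why: Wittig olefination with the non-stabilised ylide 9 is far faster at the aldehyde than at the amide and, with no excess base at −78 °C, should not epimerise C5; the Z-alkene is expected to predominate, and the geometry is irrelevant because the double bond is hydrogenated in step 10.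

Step 7
Reactants: 10 (3S,5R,6Z)-3,5-bis(tert-butyldimethylsilyloxy)-N-methoxy-N-methyloct-6-enamide
Product: 11 (3S,5R,6Z)-3,5-bis(tert-butyldimethylsilyloxy)oct-6-enal
Conditions: i-Bu2AlH, THF, −78 °C; aq. potassium sodium tartrate work-up
Reagents that add atoms: none
Why: Partial hydride reduction of an N-methoxy-N-methylamide with i-Bu2AlH reliably stops at the aldehyde oxidation level, since over-reduction is blocked until aqueous work-up, and the alkene and silyl ethers are inert.

Step 8
Reactants: 12 4-bromo-2-methoxyphenol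
Product: 13 1-(benzyloxy)-4-bromo-2-methoxybenzene
Conditions: BnBr, K2CO3, DMF, rt
Reagents that add atoms: benzyl bromide, BrCc1ccccc1
Why: Williamson ether synthesis on the phenoxide masks the phenol as a benzyl ether that tolerates organolithium chemistry and is removed without an extra step in the hydrogenation of step 10.

Step 9
Reactants: 11 (3S,5R,6Z)-3,5-bis(tert-butyldimethylsilyloxy)oct-6-enal, 13 1-(benzyloxy)-4-bromo-2-methoxybenzene
Product: 16 (1RS,3R,5R,6Z)-1-[4-(benzyloxy)-3-methoxyphenyl]-3,5-bis(tert-butyldimethylsilyloxy)oct-6-en-1-yl acetate, via aryllithium 14 (not isolated), via lithium alkoxide 15 (not isolated)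
Conditions: 13, n-BuLi, THF, −78 °C; then 11, −78 °C; then Ac2O, −78 to 0 °C
Reagents that add atoms: acetic anhydride, CC(=O)OC(C)=O
Why: Bromine–lithium exchange gives aryllithium 14, whose 1,2-addition to the aldehyde at −78 °C should outrun enolisation, and O-acylation of alkoxide 15 in the same flask turns the benzylic oxygen into an acetate that is easy to hydrogenolyse; the new C1 centre is formed as a mixture of epimers, which does not matter because it is erased in step 10.

Step 10
Reactants: 16 (1RS,3R,5R,6Z)-1-[4-(benzyloxy)-3-methoxyphenyl]-3,5-bis(tert-butyldimethylsilyloxy)oct-6-en-1-yl acetate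
Product: 17 4-[(3R,5S)-3,5-bis(tert-butyldimethylsilyloxy)octyl]-2-methoxyphenol
Conditions: H2 (1 atm), Pd/C, EtOAc, rt
Reagents that add atoms: none
Why: Heterogeneous catalytic hydrogenation over Pd/C should saturate the C6=C7 bond, hydrogenolyse the benzyl ether and hydrogenolyse the electron-rich benzylic C–OAc bond in one operation, while the silyl ethers and both carbinol centres stay untouched in the non-nucleophilic solvent.

Step 11
Reactants: 17 4-[(3R,5S)-3,5-bis(tert-butyldimethylsilyloxy)octyl]-2-methoxyphenol
Product: 18 4-[(3R,5S)-3,5-dihydroxyoctyl]-2-methoxyphenol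
Conditions: 48% aq. HF, MeCN, 0 °C to rt
Reagents that add atoms: none
Why: Fluoride-mediated desilylation under acidic conditions cleaves only Si–O bonds, so the configuration at C3 and C5 is retained and the free phenol is not exposed to base.

Step 12
Reactants: 18 4-[(3R,5S)-3,5-dihydroxyoctyl]-2-methoxyphenol
Product: 19 (3R,5S)-1-(4-acetoxy-3-methoxyphenyl)octane-3,5-diyl diacetate
Conditions: Ac2O, pyridine, DMAP (cat.), CH2Cl2, rt
Reagents that add atoms: acetic anhydride, CC(=O)OC(C)=O
Why: Exhaustive DMAP-catalysed O-acylation esterifies both secondary alcohols and, unavoidably, the phenol, which is more reliable than trying to acylate the alcohols selectively in the presence of the phenol.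

Step 13
Reactants: 19 (3R,5S)-1-(4-acetoxy-3-methoxyphenyl)octane-3,5-diyl diacetate
Product: 20 (3R,5S)-1-(4-hydroxy-3-methoxyphenyl)octane-3,5-diyl diacetate
Conditions: pyrrolidine (1.5 equiv), CH2Cl2, 0 °C to rt
Reagents that add atoms: none
Why: Chemoselective aminolysis: the aryl acetate, with its much better phenoxide leaving group, should be cleaved by the secondary amine under conditions where the two secondary alkyl acetates do not react, releasing the phenol of the target.

**Compound list**

1 | cis,cis-cyclohexane-1,3,5-triol (all-cis) | O[C@H]1C[C@@H](O)C[C@@H](O)C1 | starting material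
2 | all-cis-3,5-bis(tert-butyldimethylsilyloxy)cyclohexan-1-ol (meso) | O[C@H]1C[C@@H](O[Si](C)(C)C(C)(C)C)C[C@@H](O[Si](C)(C)C(C)(C)C)C1 | intermediate
3 | cis-3,5-bis(tert-butyldimethylsilyloxy)cyclohexan-1-one (meso, 3R,5S) | O=C1C[C@@H](O[Si](C)(C)C(C)(C)C)C[C@@H](O[Si](C)(C)C(C)(C)C)C1 | intermediate
4 | Criegee adduct, (3R,5S)-3,5-bis(tert-butyldimethylsilyloxy)-1-hydroxycyclohexyl 3-chloroperoxybenzoate (C1 undefined) | OC1(OOC(=O)c2cccc(Cl)c2)C[C@@H](O[Si](C)(C)C(C)(C)C)C[C@@H](O[Si](C)(C)C(C)(C)C)C1 | intermediate (not isolated)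
5 | (4S,6R)-4,6-bis(tert-butyldimethylsilyloxy)oxepan-2-one | O=C1C[C@@H](O[Si](C)(C)C(C)(C)C)C[C@@H](O[Si](C)(C)C(C)(C)C)CO1 | intermediate
6 | (3S,5R)-3,5-bis(tert-butyldimethylsilyloxy)-6-hydroxy-N-methoxy-N-methylhexanamide | CON(C)C(=O)C[C@@H](O[Si](C)(C)C(C)(C)C)C[C@@H](O[Si](C)(C)C(C)(C)C)CO | intermediate
7 | (3S,5R)-3,5-bis(tert-butyldimethylsilyloxy)-N-methoxy-N-methyl-6-oxohexanamide | CON(C)C(=O)C[C@@H](O[Si](C)(C)C(C)(C)C)C[C@@H](O[Si](C)(C)C(C)(C)C)C=O | intermediate
8 | ethyltriphenylphosphonium bromide | CC[P+](c1ccccc1)(c1ccccc1)c1ccccc1.[Br-] | starting material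
9 | ethylidenetriphenylphosphorane | CC=P(c1ccccc1)(c1ccccc1)c1ccccc1 | intermediate (not isolated)
10 | (3S,5R,6Z)-3,5-bis(tert-butyldimethylsilyloxy)-N-methoxy-N-methyloct-6-enamide | CON(C)C(=O)C[C@@H](O[Si](C)(C)C(C)(C)C)C[C@@H](O[Si](C)(C)C(C)(C)C)/C=C\C | intermediate
11 | (3S,5R,6Z)-3,5-bis(tert-butyldimethylsilyloxy)oct-6-enal | O=CC[C@@H](O[Si](C)(C)C(C)(C)C)C[C@@H](O[Si](C)(C)C(C)(C)C)/C=C\C | intermediate
12 | 4-bromo-2-methoxyphenol | COc1cc(Br)ccc1O | starting material
13 | 1-(benzyloxy)-4-bromo-2-methoxybenzene | COc1cc(Br)ccc1OCc1ccccc1 | intermediate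
14 | [4-(benzyloxy)-3-methoxyphenyl]lithium | [Li]c1ccc(OCc2ccccc2)c(OC)c1 | intermediate (not isolated)
15 | lithium (1RS,3R,5R,6Z)-1-[4-(benzyloxy)-3-methoxyphenyl]-3,5-bis(tert-butyldimethylsilyloxy)oct-6-en-1-olate | [Li]OC(C[C@@H](O[Si](C)(C)C(C)(C)C)C[C@@H](O[Si](C)(C)C(C)(C)C)/C=C\C)c1ccc(OCc2ccccc2)c(OC)c1 | intermediate (not isolated)
16 | (1RS,3R,5R,6Z)-1-[4-(benzyloxy)-3-methoxyphenyl]-3,5-bis(tert-butyldimethylsilyloxy)oct-6-en-1-yl acetate (C1 epimers) | CC(=O)OC(C[C@@H](O[Si](C)(C)C(C)(C)C)C[C@@H](O[Si](C)(C)C(C)(C)C)/C=C\C)c1ccc(OCc2ccccc2)c(OC)c1 | intermediate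
17 | 4-[(3R,5S)-3,5-bis(tert-butyldimethylsilyloxy)octyl]-2-methoxyphenol | COc1cc(CC[C@@H](O[Si](C)(C)C(C)(C)C)C[C@@H](O[Si](C)(C)C(C)(C)C)CCC)ccc1O | intermediate
18 | 4-[(3R,5S)-3,5-dihydroxyoctyl]-2-methoxyphenol | COc1cc(CC[C@@H](O)C[C@@H](O)CCC)ccc1O | intermediate
19 | (3R,5S)-1-(4-acetoxy-3-methoxyphenyl)octane-3,5-diyl diacetate | COc1cc(CC[C@@H](OC(C)=O)C[C@@H](OC(C)=O)CCC)ccc1OC(C)=O | intermediate
20 | (3R,5S)-1-(4-hydroxy-3-methoxyphenyl)octane-3,5-diyl diacetate | CCC[C@@H](C[C@@H](CCc1ccc(O)c(OC)c1)OC(C)=O)OC(C)=O | target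

**Step count**

Total: 13 steps. Longest linear sequence: 12 steps (steps 1–7 and 9–13, from triol 1); step 8 is a one-step side branch.

**Steps most likely to fail**

Step 3. Discrimination between the two enantiotopic methylenes may be incomplete on a ketone with two bulky silyloxy groups. The Lewis acid together with the carboxylic acid formed may also strip a silyl ether or start β-elimination. The fallback keeps the meso ketone but uses another desymmetrising event. Starting from 3, enantiotopic-proton-selective deprotonation with lithium bis[(R)-1-phenylethyl]amide or its antipode (the one that removes a proton from the methylene destined to become C6), in THF at −78 °C with Me3SiCl present as internal quench, should give the silyl enol ether {[(3R,5S)-3,5-bis(tert-butyldimethylsilyloxy)cyclohex-1-en-1-yl]oxy}trimethylsilane F1. Ozonolysis in CH2Cl2/MeOH at −78 °C with NaBH4 work-up cleaves the enol double bond (C1=C6 in the numbering of 3) to the acid at C1 and the primary alcohol at C6, (3S,5R)-3,5-bis(tert-butyldimethylsilyloxy)-6-hydroxyhexanoic acid F2. Amide coupling with MeNH(OMe)·HCl (EDC·HCl, HOBt, i-Pr2NEt, CH2Cl2) then returns to the route at 6.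

Step 9. The aryllithium may act as a base on the β-silyloxy aldehyde, leading to enolisation and loss of silanolate, and acylation of the hindered alkoxide may stay incomplete. The fallback adds the aryl group at the amide oxidation level, so that no free β-silyloxy carbonyl compound meets the organolithium. Starting from 10, addition of aryllithium 14 (from 13 and n-BuLi, THF, −78 °C) should give, after work-up, the aryl ketone (3S,5R,6Z)-1-[4-(benzyloxy)-3-methoxyphenyl]-3,5-bis(tert-butyldimethylsilyloxy)oct-6-en-1-one F3. Reduction with NaBH4 in MeOH at 0 °C gives the benzylic alcohol (1RS,3R,5R,6Z)-1-[4-(benzyloxy)-3-methoxyphenyl]-3,5-bis(tert-butyldimethylsilyloxy)oct-6-en-1-ol F4, and acetylation (Ac2O, pyridine, DMAP) rejoins the route at 16.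

Step 10. Cleavage of the benzylic C–O bond may lag behind debenzylation and alkene saturation, and ionisation of the electron-rich benzylic position may lead to capture by the C5 oxygen, closing a tetrahydropyran. The fallback forms the aryl–C1 bond without any benzylic oxygen.
- Starting from 11, NaBH4 in MeOH at 0 °C gives (3R,5R,6Z)-3,5-bis(tert-butyldimethylsilyloxy)oct-6-en-1-ol F5.
- I2, PPh3 and imidazole in CH2Cl2 convert it into (3S,5R,6Z)-3,5-bis(tert-butyldimethylsilyloxy)-1-iodooct-6-ene F6.
- Zinc insertion (Zn dust, LiCl, THF) gives [(3S,5R,6Z)-3,5-bis(tert-butyldimethylsilyloxy)oct-6-en-1-yl]zinc iodide F7.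
- Negishi coupling of F7 with aryl bromide 13 (Pd(OAc)2, SPhos, THF, rt to 50 °C) gives 1-(benzyloxy)-4-[(3R,5R,6Z)-3,5-bis(tert-butyldimethylsilyloxy)oct-6-en-1-yl]-2-methoxybenzene F8.
- Hydrogenation (H2, Pd/C, EtOAc) then only has to saturate the alkene and remove the benzyl group, and the route is rejoined at 17.

Further compounds
F1 | step 3 | {[(3R,5S)-3,5-bis(tert-butyldimethylsilyloxy)cyclohex-1-en-1-yl]oxy}trimethylsilane | C[Si](C)(C)OC1=C[C@H](O[Si](C)(C)C(C)(C)C)C[C@H](O[Si](C)(C)C(C)(C)C)C1
F2 | step 3 | (3S,5R)-3,5-bis(tert-butyldimethylsilyloxy)-6-hydroxyhexanoic acid | OC(=O)C[C@@H](O[Si](C)(C)C(C)(C)C)C[C@@H](O[Si](C)(C)C(C)(C)C)CO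
F3 | step 9 | (3S,5R,6Z)-1-[4-(benzyloxy)-3-methoxyphenyl]-3,5-bis(tert-butyldimethylsilyloxy)oct-6-en-1-one | O=C(C[C@@H](O[Si](C)(C)C(C)(C)C)C[C@@H](O[Si](C)(C)C(C)(C)C)/C=C\C)c1ccc(OCc2ccccc2)c(OC)c1
F4 | step 9 | (1RS,3R,5R,6Z)-1-[4-(benzyloxy)-3-methoxyphenyl]-3,5-bis(tert-butyldimethylsilyloxy)oct-6-en-1-ol | OC(C[C@@H](O[Si](C)(C)C(C)(C)C)C[C@@H](O[Si](C)(C)C(C)(C)C)/C=C\C)c1ccc(OCc2ccccc2)c(OC)c1
F5 | step 10 | (3R,5R,6Z)-3,5-bis(tert-butyldimethylsilyloxy)oct-6-en-1-ol | OCC[C@@H](O[Si](C)(C)C(C)(C)C)C[C@@H](O[Si](C)(C)C(C)(C)C)/C=C\C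
F6 | step 10 | (3S,5R,6Z)-3,5-bis(tert-butyldimethylsilyloxy)-1-iodooct-6-ene | ICC[C@@H](O[Si](C)(C)C(C)(C)C)C[C@@H](O[Si](C)(C)C(C)(C)C)/C=C\C
F7 | step 10 | [(3S,5R,6Z)-3,5-bis(tert-butyldimethylsilyloxy)oct-6-en-1-yl]zinc iodide | I[Zn]CC[C@@H](O[Si](C)(C)C(C)(C)C)C[C@@H](O[Si](C)(C)C(C)(C)C)/C=C\C
F8 | step 10 | 1-(benzyloxy)-4-[(3R,5R,6Z)-3,5-bis(tert-butyldimethylsilyloxy)oct-6-en-1-yl]-2-methoxybenzene | COc1cc(CC[C@@H](O[Si](C)(C)C(C)(C)C)C[C@@H](O[Si](C)(C)C(C)(C)C)/C=C\C)ccc1OCc1ccccc1
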